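The runs come from a simulation with constants of no real substance, and the scatter is random.

The target rose, then fell.

| setting | Wednesday's | Tuesday's | flask |
|---|---|---|---|
| starting material | 0.15 M | 0.15 M | 0.15 M |
| first nucleophile | 0.037 M | 0.056 M | 0.0750 M |
| second nucleophile | 0.30 M | 0.30 M | 0.300 M |
| remark | run made earlier | run made earlier |  |
| time |  |  | 2.5 h |

- Wednesday's (time / h: target / %): 0.0500: 9.9; 0.133: 17.2; 0.417: 13.6; 1.00: 5.9; 3.00: 0.8
- Tuesday's (time / h: target / %): 0.0500: 12.8; 0.133: 24.3; 0.417: 20.2; 1.00: 9.1; 3.00: 0.8

(each reading ± 0.3 percentage points)

- when, up to 2.5 h, the flask holds most target
- the amount of target, in percent of the starting material charged, at that time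

- the analysis behind the earlier runs scatters by 0.3 percentage points, standard deviation

One target takes one first nucleophile, so I began with the ceiling, c(first nucleophile)/c(starting material), which was 50.0% in the flask. Over their own ceilings, the highest readings gave 0.697 on Wednesday and 0.651 on Tuesday. The flask's first nucleophile lay one equal step further, so I continued the fall to 0.604. The share of its ceiling that a flask holds at its peak is the keep fraction, and this was my value of it for the flask.

I asked what each number could move. The ceiling moved the height in proportion, and it came straight from the charges. The flask's second nucleophile matched the charge of both runs, so it gave no correction. Tuesday's highest reading, off by 0.3 percentage points, would have moved my height by 0.8 points. A further doubt was that Tuesday's highest reading need not be that run's peak, which lay between 0.0500 h and 0.417 h.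

So I reckoned 30.2% for the flask's peak. The forecast gave more, 32% at 0.2 h, holding that “the second nucleophile, in excess, then removes it”.

The flask gave 31.9% at 0.215 h, a keep fraction of 0.638.

    starting material → intermediate (k = 0.112 min⁻¹)
    first nucleophile + intermediate → target (k = 15.6 M⁻¹ min⁻¹)
    second nucleophile + intermediate → other capture product (k = 1.33 M⁻¹ min⁻¹)
    intermediate → solvolysis product (k = 0.0644 min⁻¹)
    second nucleophile ⇌ dormant form (K = 0.192, k = 0.538 min⁻¹)
    2 starting material → homo dimer (k = 0.00111 M⁻¹ min⁻¹)
    second nucleophile + target → over-reaction product (k = 0.154 M⁻¹ min⁻¹)

The neighbouring flask had 0.75 M of second nucleophile and the same charges of first nucleophile and starting material, so its ceiling was again 50.0%, and the keep fraction, read from runs at 0.30 M of second nucleophile, gave 30.2% once more. That flask reached 18.2%, a keep fraction of 0.364. At its end it held 54.7% of other capture product.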